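## Structural features

The target is a linear tetramer of phenylpropanoid units. A guaiacylglycerol (unit A: ring A, C7–C9) is joined through O–C8 to the 4-oxygen of a syringylglycerol (unit B: ring B, C7′–C9′). C8′ of unit B is joined through oxygen to the 4-position of a syringyl ring C, and ring C sits on C2 of a 2,3-dihydrobenzofuran (ring D) carrying a hydroxymethyl group on C3, a methoxy group on C7 and an (E)-propenal chain on C5. The six stereocentres form three adjacent pairs, C7/C8 (7R,8S, erythro), C7′/C8′ (7′R,8′S, erythro) and C2/C3 (2R,3S, trans); each pair is separated from the next by a para-disubstituted benzene ring, so no pair can direct another. Fragile functions are the enal, the free phenol of ring A (which makes C7 a para-hydroxybenzylic carbinol, open to quinone methide formation and loss of configuration under acid or strong base), the benzylic carbinol C7′, the benzylic ether C2, and the four electron-rich arenes. The dihydrobenzofuran is the easier part, because its trans arrangement is the thermodynamic one and only C3 needs reagent control. The real difficulty lies in the two erythro arylglycerol β-aryl ether units: in both the ether oxygen belongs to a hindered 2,6-dimethoxyphenol, and the established enantioselective routes (boron aldol of aryloxyacetyl imides, dihydroxylation of cinnamates, transfer hydrogenation of aryloxy keto esters) favour the threo series. The key step exploits that C8′ bears three different neighbours: the aryloxy oxygen of ring C, the carboxyl-level carbon C9′ and the carbinol carbon C7′. It is therefore treated as a carbene carbon placed between an O–H donor (the ring C phenol) and a C=O acceptor (the ring B aldehyde); C8 of unit A has the same environment, with ring B as donor and ring A as acceptor.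

## Logic of the disconnections

28 to 27: three O–Si bonds are cut (O7′, O9′ and the oxygen of the C3 hydroxymethyl group). Silyl ethers are kept to the end because they are the only protecting groups that can be removed at near-neutral pH next to an enal, a free phenol and three benzylic C–O bonds. The forward step must use buffered fluoride.

27 to 24 and 25: the C5–C(vinyl) bond is cut. The enal is the most fragile function and its styrene-type double bond would not survive the carbene chemistry that builds the ether units, so it is introduced after the last carbene step. An aryl bromide, inert to everything before, is carried instead. The forward coupling must run on an electron-rich aryl bromide in the presence of a free phenol and three hydroxyl groups, which calls for a masked aldehyde and a mild base.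

24 to 23: no skeletal bond is cut. C9 is taken back to the ester level and the ring A phenol to its acetate. One hydride step must do both.

23 to 21, 17 and 22: the O–C8 and C7–C8 bonds are cut, so that unit A falls into a phenol, a diazo ester and an aldehyde. The classical alternative, etherification with an α-bromo-β-keto ester followed by hydride reduction, is rejected because it would create C7 and C8 without control of absolute configuration. The forward step needs 21 to be the only O–H donor, so O7′ and O9′ must be silylated.

21 to 19 to 18: O–Si bonds are cut, then C9′ is returned to the ester level and the ring B phenol to its acetate. The reduction is placed directly after the key step because it removes the acidic C8′–H and so secures both new stereocentres. The acetate is chosen so that this same hydride step frees the ring B phenol without acid.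

18 to 15, 17 and 16: the O–C8′ and C7′–C8′ bonds are cut. This is the key disconnection: it removes two bonds and two stereocentres at once and leaves three simple components. The forward step must trap the oxonium ylide or enol with the aldehyde faster than it undergoes the 1,2-proton shift, and a chiral acid must fix both the erythro relationship and the absolute configuration.

15 to 13 to 11: one O–Si bond is cut, then the O1–C2 bond of the dihydrofuran ring. The ring closure is stereoconvergent at C2, so only C3 needs prior control. The forward step needs both phenols free and must tolerate acid; the two MOM ethers of 11 are chosen so that one acid treatment deprotects and cyclises.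

11 to 10 to 7 and 9: the oxidation level at the later hydroxymethyl carbon is adjusted, then the C2–C3 bond of the later dihydrofuran is cut. This aldol disconnection joins rings C and D and sets C3 through the auxiliary. The forward step needs a syn-selective boron aldol of an arylacetyl imide.

7 to 4 and 5, and 4 to 3 to 2 to 1: the N-acyl bond is cut, then the bond between the benzylic carbon and the carboxyl carbon. A commercial benzaldehyde already carries all four substituents of ring D in the right positions, so only a one-carbon homologation is needed.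

9 and 16 to 8: only O–C bonds of protecting groups are cut. One commercial phenolic aldehyde serves as ring C (as the acid-labile acetal ether 9) and as ring B (as the hydride-labile, electron-poorer acetate 16).

## Other disconnections considered

Alternative 1: The cut is the O1–C2 bond of the dihydrofuran ring. In the forward sense catalytic TsOH ionises the para-hydroxybenzylic carbinol of the open-chain bisphenol, either compound 12 of the route or its C1 epimer A2, to the same protonated para-quinone methide. The ortho-phenol of ring D then adds (5-exo-trig) to give the trans-dihydrobenzofuran A1, which is identical with 13.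
- In its favour: the closure is stereoconvergent, so the preceding step need control C3 only and could be a cheaper, non-diastereoselective enolate addition. It is catalytic, metal-free and under thermodynamic control. In reliability it is clearly the better of the two key steps, since it is a long-established mode of reactivity and the ylide trapping of step 11 is not.
- Against it here: as the pivot of the plan it solves only the C2/C3 pair and leaves both erythro ether units to stepwise aldol chemistry with its threo bias. It also needs a free para-phenol on ring C and acid in the presence of electron-rich rings.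
- Comparison: the two plans cut different bonds and do not exclude each other. The chosen route uses this very closure as step 8, so for rings C and D they are equal in mechanism and step count. A plan resting on Alternative 1 alone would be expected to need some four to six more steps for units A and B.

Alternative 2: The cuts are C3a–C7a and C4–C5, so ring D is built rather than bought. In the forward sense the pyridazinyl ether A4, carrying a tethered terminal alkyne, is heated. The alkyne adds across the two pyridazine carbons next to the N–N unit (intramolecular inverse-electron-demand Diels–Alder reaction), and cycloreversion with loss of N2 gives the benzene ring and the dihydrofuran ring of A3 together.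
- In its favour: the substituent pattern of ring D follows unambiguously from the heterocycle. Both stereocentres are set in the open chain and are not touched by the pericyclic step, with no benzylic cation and no epimerisable ester; on configurational safety in the ring-forming step this is better than the chosen closure. The step needs no reagent. The silyl pair of A3 (triisopropylsilyl on the phenol, TBS on the alcohol) already provides the differentiation that the chosen route reaches by silylation and selective desilylation, which makes it equal or slightly better there.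
- Against it here: pyridazines are reluctant azadienes and the methoxy and alkoxy donors on A4 make it more so. Temperatures near 200 °C must be expected, at which the benzylic heteroaryl ether next to the electron-rich ring C may ionise or eliminate. The assembly of A4 needs a regioselective heteroaryl ether formation and an independent asymmetric construction of its two stereocentres. The aryl chloride of A3 is a poorer handle than a bromide for the late attachment of the propenal chain.
- Comparison: in step economy it is the longer plan, because the arene is constructed. Like Alternative 1 it addresses only the C2/C3 pair.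

Alternative 3: The cut is the C2–C3 bond. In the forward sense the aryldiazoacetate A6 loses N2 over Rh2(S-PTTL)4 and the carbene inserts into the benzylic C–H bond of the ring C benzyl ether (1,5-insertion, five-membered ring). This gives the cis ester A7, which DBU equilibrates to the trans ester A5.
- In its favour: enantiocontrol is catalytic, with no stoichiometric auxiliary and no boron aldol, which is better in atom economy. C–H insertion is an established mode of dirhodium carbenes for this ring system, so its carbene step is safer than that of step 11. A6 would be reached from 4 by esterification, exchange of the phenol protecting group for the ring C benzyl group and diazo transfer, so the step count for rings C and D is equal or shorter by about one step. No acid is needed.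
- Against it here: the enantiomeric purity rests on the catalyst alone and no diastereomeric intermediate allows upgrading. The base equilibration passes through an ester enolate β to an aryloxide leaving group, so reversible E1cB ring opening could erode C2 as well as C3. The electron-rich ring C invites Buchner-type addition of the carbene. Diazo transfer adds a sulfonyl azide hazard.
- Comparison: structurally it again addresses only C2/C3. Mechanistically it shares the dirhodium carbene manifold with the chosen plan but uses it where the outcome is more predictable.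

Key step: step 11

Remark on the chemistry: locants are C7–C9 for unit A (ring A), C7′–C9′ for unit B (ring B), and benzofuran numbering (O1, C2, C3, C3a–C7a) for ring D with ring C on C2; TBS is tert-butyldimethylsilyl and MOM is methoxymethyl.
Remark on the chemistry: ethyl diazoacetate (commercial solution) replaces the more hazardous methyl ester and the ring B aldehyde is carried as its acetate instead of an acetal-type ether; both are spectator or protecting-group changes, and the bonds formed and the skeletons of 15 and 18 are unchanged.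
Remark on the chemistry: the esters 18 and 23 are (2R,3R) by the CIP rules although C8′ and C8 have the same spatial arrangement as in the (8′S) and (8S) diols; the descriptor changes because the carboxyl carbon outranks the carbinol carbon, not because of an inversion.
Remark on the chemistry: the sense of induction of the phosphoric acid in steps 11 and 14 cannot be deduced from precedent; TRIP, 3,3′-bis(2,4,6-triisopropylphenyl)-1,1′-binaphthyl-2,2′-diyl hydrogen phosphate, is commercial as either antipode, and a first screening settles the choice.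

## Steps

Step 1
Reactants: 1 5-bromo-2-hydroxy-3-methoxybenzaldehyde
Product: 2 5-bromo-3-methoxy-2-(methoxymethoxy)benzaldehyde
Conditions: MOMCl, iPr2NEt, CH2Cl2, 0 °C → rt
Reagents that add atoms: chloromethyl methyl ether (MOMCl), COCCl
Why: O-alkylation of the phenoxide (Williamson type); the MOM ether masks the ring D phenol through the basic and boron-mediated steps and is removed by the same acid that later closes the furan ring.

Step 2
Reactants: 2 5-bromo-3-methoxy-2-(methoxymethoxy)benzaldehyde
Product: 3 2-[5-bromo-3-methoxy-2-(methoxymethoxy)phenyl]acetonitrile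
Conditions: TosMIC, t-BuOK, DME, −35 °C; then MeOH, reflux
Reagents that add atoms: p-toluenesulfonylmethyl isocyanide (TosMIC), Cc1ccc(cc1)S(=O)(=O)C[N+]#[C-]
Why: Van Leusen reductive cyanation: the TosMIC anion adds to the aldehyde, the oxazoline opens and on methanolysis loses formate and sulfinate, so the aldehyde carbon becomes the benzylic CH2 and one nitrile carbon is added. The basic medium leaves the MOM ether and the aryl bromide untouched.

Step 3
Reactants: 3 2-[5-bromo-3-methoxy-2-(methoxymethoxy)phenyl]acetonitrile
Product: 4 2-[5-bromo-3-methoxy-2-(methoxymethoxy)phenyl]acetic acid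
Conditions: KOH, EtOH/H2O (1:1), reflux; then 1 M HCl to pH 4, 0 °C
Reagents that add atoms: water, O
Why: Base hydrolysis of the nitrile to the carboxylate; the acidification is kept cold and mild because of the MOM ether.

Step 4
Reactants: 4 2-[5-bromo-3-methoxy-2-(methoxymethoxy)phenyl]acetic acid; 5 (R)-4-benzyloxazolidin-2-one
Product: 7 (R)-4-benzyl-3-{2-[5-bromo-3-methoxy-2-(methoxymethoxy)phenyl]acetyl}oxazolidin-2-one, via mixed pivalic anhydride 6 (not isolated)
Conditions: PivCl, Et3N, THF, −20 °C; then LiCl, 5, −20 °C → rt
Reagents that add atoms: none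
Why: N-acylation of the oxazolidinone by the mixed anhydride under LiCl/Et3N activation; no strong base is needed, so the acidic arylacetyl position is not disturbed.

Step 5
Reactants: 8 syringaldehyde (4-hydroxy-3,5-dimethoxybenzaldehyde)
Product: 9 3,5-dimethoxy-4-(methoxymethoxy)benzaldehyde
Conditions: MOMCl, iPr2NEt, CH2Cl2, 0 °C → rt
Reagents that add atoms: chloromethyl methyl ether (MOMCl), COCCl
Why: O-alkylation of the phenoxide; the ring C phenol must be masked for the boron aldol and is freed together with the ring D phenol in step 8.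

Step 6
Reactants: 7 (R)-4-benzyl-3-{2-[5-bromo-3-methoxy-2-(methoxymethoxy)phenyl]acetyl}oxazolidin-2-one; 9 3,5-dimethoxy-4-(methoxymethoxy)benzaldehyde
Product: 10 (R)-4-benzyl-3-{(2R,3R)-2-[5-bromo-3-methoxy-2-(methoxymethoxy)phenyl]-3-[3,5-dimethoxy-4-(methoxymethoxy)phenyl]-3-hydroxypropanoyl}oxazolidin-2-one
Conditions: Bu2BOTf, iPr2NEt, CH2Cl2, −78 °C → 0 °C; then pH 7 buffer, MeOH, 30% H2O2, 0 °C
Reagents that add atoms: none
Why: Evans syn aldol reaction: the Z-boron enolate reacts through a Zimmerman–Traxler chair on the face opposite the benzyl group of the (R)-auxiliary, which sets the aryl-bearing carbon (the later C3, S in the benzofuran) and the syn carbinol. Only the former matters, since the carbinol centre is re-set in step 8.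

Step 7
Reactants: 10 (R)-4-benzyl-3-{(2R,3R)-2-[5-bromo-3-methoxy-2-(methoxymethoxy)phenyl]-3-[3,5-dimethoxy-4-(methoxymethoxy)phenyl]-3-hydroxypropanoyl}oxazolidin-2-one
Product: 11 (1R,2S)-2-[5-bromo-3-methoxy-2-(methoxymethoxy)phenyl]-1-[3,5-dimethoxy-4-(methoxymethoxy)phenyl]propane-1,3-diol
Conditions: LiBH4, MeOH (1 equiv), THF, 0 °C
Reagents that add atoms: none
Why: Reductive cleavage of the N-acyloxazolidinone to the primary alcohol with release of the auxiliary; the cold hydride conditions should avoid retro-aldol cleavage and leave both stereocentres untouched.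

Step 8
Reactants: 11 (1R,2S)-2-[5-bromo-3-methoxy-2-(methoxymethoxy)phenyl]-1-[3,5-dimethoxy-4-(methoxymethoxy)phenyl]propane-1,3-diol
Product: 13 [(2R,3S)-5-bromo-2-(4-hydroxy-3,5-dimethoxyphenyl)-7-methoxy-2,3-dihydrobenzofuran-3-yl]methanol, via free bisphenol diol 12 (not isolated)
Conditions: 2 M HCl, MeOH/THF (1:1), 40 °C, high dilution
Reagents that add atoms: none
Why: Acid-catalysed acetal exchange removes both MOM groups (the formaldehyde unit ends as dimethoxymethane); the para-hydroxybenzylic carbinol of 12 then ionises to the protonated para-quinone methide and the ring D phenol adds in a 5-exo-trig closure. C3 is not touched and C2 is formed reversibly, so the thermodynamically preferred trans isomer (2R) should result.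

Step 9
Reactants: 13 [(2R,3S)-5-bromo-2-(4-hydroxy-3,5-dimethoxyphenyl)-7-methoxy-2,3-dihydrobenzofuran-3-yl]methanol
Product: 15 4-[(2R,3S)-5-bromo-3-(tert-butyldimethylsilyloxymethyl)-7-methoxy-2,3-dihydrobenzofuran-2-yl]-2,6-dimethoxyphenol, via bis-silyl ether 14 (not isolated)
Conditions: TBSCl (2.5 equiv), imidazole, DMF, rt; then MeOH, K2CO3 (1.2 equiv), rt
Reagents that add atoms: tert-butyldimethylsilyl chloride (TBSCl), CC(C)(C)[Si](C)(C)Cl
Why: Silylation of both hydroxyl groups followed by carbonate-mediated methanolysis, which cleaves aryl silyl ethers (phenoxide leaving group) much faster than alkyl silyl ethers; this avoids a selectivity problem between the primary alcohol and the phenol.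

Step 10
Reactants: 8 syringaldehyde (4-hydroxy-3,5-dimethoxybenzaldehyde)
Product: 16 4-formyl-2,6-dimethoxyphenyl acetate
Conditions: Ac2O, pyridine, DMAP (cat.), CH2Cl2, rt
Reagents that add atoms: acetic anhydride, CC(=O)OC(C)=O
Why: O-acetylation; the acetate keeps the aldehyde's own phenol from acting as O–H donor in step 11, makes the aldehyde more electrophilic than an ether would, and is cleaved by the hydride of step 12 without a separate step.

Step 11
Reactants: 15 4-[(2R,3S)-5-bromo-3-(tert-butyldimethylsilyloxymethyl)-7-methoxy-2,3-dihydrobenzofuran-2-yl]-2,6-dimethoxyphenol; 16 4-formyl-2,6-dimethoxyphenyl acetate; 17 ethyl diazoacetate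
Product: 18 ethyl (2R,3R)-3-(4-acetoxy-3,5-dimethoxyphenyl)-2-{4-[(2R,3S)-5-bromo-3-(tert-butyldimethylsilyloxymethyl)-7-methoxy-2,3-dihydrobenzofuran-2-yl]-2,6-dimethoxyphenoxy}-3-hydroxypropanoate
Conditions: Rh2(OAc)4 (2 mol%), TRIP (10 mol%, whichever enantiomer leads to 18), 4 Å molecular sieves, CH2Cl2, 0 °C; 16 (2 equiv); 17 (1.5 equiv) added over 6 h
Reagents that add atoms: none
Why: Proposed new method: Rh2(OAc)4 (divalent rhodium) decomposes 17 to an acceptor carbene, the phenol oxygen of 15 adds to it, and the oxonium ylide (or the enol formed from it by proton transfer to the ester carbonyl) is intercepted by aldehyde 16, which the chiral phosphoric acid activates by hydrogen bonding, before the 1,2-proton shift to the plain O–H insertion product can occur; O–C8′ and C7′–C8′ are thus formed in one operation and no ring is closed. The closest known reaction type is the Rh2(OAc)4-catalysed three-component coupling of aryldiazoacetates, alcohols and aldehydes or imines through oxonium ylide trapping with chiral acid co-catalysts; new here are the acceptor-only diazoacetate, whose ylide is shorter-lived, and a phenol as the O–H donor. C7′ and C8′ are both set in the C–C bond-forming event inside the hydrogen-bonded pocket of the phosphoric acid, which should bind the enol O–H and the aldehyde C=O at the same time; the acid must supply both the erythro (anti) relationship and the absolute sense, and the remote C2/C3 centres of 15 should exert no influence. The selectivity needed is trapping over proton shift: it is served by the acetate on 16 (a more electrophilic aldehyde), by the twofold excess of 16, by slow addition of 17 at low temperature, and possibly by the two ortho-methoxy groups of the phenol, which can hold the oxonium proton by hydrogen bonding. Chemoselectivity rests on the silyl ether on the primary alcohol (the only other O–H donor) and on the absence of alkenes; the aryl bromide, the aryl acetate and the dihydrobenzofuran should be inert to the carbene.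

Step 12
Reactants: 18 ethyl (2R,3R)-3-(4-acetoxy-3,5-dimethoxyphenyl)-2-{4-[(2R,3S)-5-bromo-3-(tert-butyldimethylsilyloxymethyl)-7-methoxy-2,3-dihydrobenzofuran-2-yl]-2,6-dimethoxyphenoxy}-3-hydroxypropanoate
Product: 19 (1R,2S)-2-{4-[(2R,3S)-5-bromo-3-(tert-butyldimethylsilyloxymethyl)-7-methoxy-2,3-dihydrobenzofuran-2-yl]-2,6-dimethoxyphenoxy}-1-(4-hydroxy-3,5-dimethoxyphenyl)propane-1,3-diol
Conditions: LiBH4, THF/MeOH (20:1), 0 °C → rt
Reagents that add atoms: none
Why: Ester reduction with LiBH4: the ethyl ester becomes the C9′ hydroxymethyl group and the aryl acetate is cleaved to the ring B phenol in the same operation. Placing it directly after the key step removes the acidic C8′–H and with it the risk of retro-aldol cleavage or epimerisation.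

Step 13
Reactants: 19 (1R,2S)-2-{4-[(2R,3S)-5-bromo-3-(tert-butyldimethylsilyloxymethyl)-7-methoxy-2,3-dihydrobenzofuran-2-yl]-2,6-dimethoxyphenoxy}-1-(4-hydroxy-3,5-dimethoxyphenyl)propane-1,3-diol
Product: 21 4-[(1R,2S)-1,3-bis(tert-butyldimethylsilyloxy)-2-{4-[(2R,3S)-5-bromo-3-(tert-butyldimethylsilyloxymethyl)-7-methoxy-2,3-dihydrobenzofuran-2-yl]-2,6-dimethoxyphenoxy}propyl]-2,6-dimethoxyphenol, via tris-silyl ether 20 (not isolated)
Conditions: TBSOTf (3.5 equiv), 2,6-lutidine, CH2Cl2, 0 °C; then MeOH, K2CO3 (3 equiv), rt
Reagents that add atoms: tert-butyldimethylsilyl triflate (TBSOTf), CC(C)(C)[Si](C)(C)OS(=O)(=O)C(F)(F)F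
Why: Exhaustive silylation (the triflate is needed for the hindered benzylic carbinol), then selective methanolysis of the aryl silyl ether as in step 9; the ring B phenol is left as the only O–H group for step 14.

Step 14
Reactants: 21 ring B phenol carrying TBS ethers on O7′ and O9′ and on the C3 hydroxymethyl group (product of step 13); 17 ethyl diazoacetate; 22 4-formyl-2-methoxyphenyl acetate (vanillin acetate)
Product: 23 ethyl (2R,3R)-3-(4-acetoxy-3-methoxyphenyl)-2-(4-{(1R,2S)-1,3-bis(tert-butyldimethylsilyloxy)-2-[4-((2R,3S)-5-bromo-3-(tert-butyldimethylsilyloxymethyl)-7-methoxy-2,3-dihydrobenzofuran-2-yl)-2,6-dimethoxyphenoxy]propyl}-2,6-dimethoxyphenoxy)-3-hydroxypropanoate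
Conditions: Rh2(OAc)4 (2 mol%), TRIP (10 mol%, whichever enantiomer leads to 23), 4 Å molecular sieves, CH2Cl2, 0 °C; 22 (2 equiv); 17 (1.5 equiv) added over 6 h
Reagents that add atoms: none
Why: Proposed new method: the same carbene/phenol/aldehyde coupling as in step 11, now with the ring B phenol of 21 (again a 2,6-dimethoxyphenol) and the acetate-activated aldehyde 22; the Rh2(OAc)4 carbene from 17 is captured by the phenol and the ylide or enol is trapped by the acid-bound aldehyde before the 1,2-proton shift, the closest known reaction type being the dirhodium-catalysed three-component coupling of aryldiazoacetates, alcohols and aldehydes with chiral acid co-catalysts. C7 and C8 are set by the same antipode of the phosphoric acid as C7′ and C8′, since both units have the same erythro configuration, and the silyl ethers leave the phenol as the only O–H donor.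

Step 15
Reactants: 23 ethyl ester of unit A attached to the bis-silylated unit B (product of step 14)
Product: 24 (1R,2S)-2-(4-{(1R,2S)-1,3-bis(tert-butyldimethylsilyloxy)-2-[4-((2R,3S)-5-bromo-3-(tert-butyldimethylsilyloxymethyl)-7-methoxy-2,3-dihydrobenzofuran-2-yl)-2,6-dimethoxyphenoxy]propyl}-2,6-dimethoxyphenoxy)-1-(4-hydroxy-3-methoxyphenyl)propane-1,3-diol
Conditions: LiBH4, THF/MeOH (20:1), 0 °C → rt
Reagents that add atoms: none
Why: Ester reduction with LiBH4 as in step 12: the ethyl ester becomes the C9 hydroxymethyl group and the ring A acetate is cleaved; silyl ethers and the aryl bromide are inert.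

Step 16
Reactants: 24 aryl bromide with free unit A and silylated unit B (product of step 15); 25 (E)-2-(3,3-diethoxyprop-1-en-1-yl)-4,4,5,5-tetramethyl-1,3,2-dioxaborolane
Product: 27 (E)-3-[(2R,3S)-2-{4-[(1R,2S)-1,3-bis(tert-butyldimethylsilyloxy)-1-(4-{[(1R,2S)-1,3-dihydroxy-1-(4-hydroxy-3-methoxyphenyl)propan-2-yl]oxy}-3,5-dimethoxyphenyl)propan-2-yl]oxy-3,5-dimethoxyphenyl}-3-(tert-butyldimethylsilyloxymethyl)-7-methoxy-2,3-dihydrobenzofuran-5-yl]prop-2-enal, via diethyl acetal 26 (not isolated)
Conditions: Pd(OAc)2 (5 mol%), SPhos (10 mol%), K3PO4, THF/H2O (10:1), 45 °C; then PPTS, acetone/H2O, rt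
Reagents that add atoms: water, O
Why: Suzuki–Miyaura coupling: zerovalent palladium (formed from Pd(OAc)2 and SPhos) adds into the C5–Br bond, the (E)-alkenylboronate transmetalates with retention of geometry and reductive elimination follows. The enal travels through the basic coupling as its diethyl acetal and is released by mild PPTS hydrolysis, under which silyl ethers and benzylic carbinols should survive.

Step 17
Reactants: 27 tris-silylated enal (product of step 16)
Product: 28 (E)-3-{(2R,3S)-2-[4-({(1R,2S)-1-[4-({(1R,2S)-1,3-dihydroxy-1-(4-hydroxy-3-methoxyphenyl)propan-2-yl}oxy)-3,5-dimethoxyphenyl]-1,3-dihydroxypropan-2-yl}oxy)-3,5-dimethoxyphenyl]-3-(hydroxymethyl)-7-methoxy-2,3-dihydrobenzofuran-5-yl}prop-2-enal (CNP0192639.1)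
Conditions: HF·pyridine, pyridine, THF, 0 °C → rt
Reagents that add atoms: none
Why: Fluoride-mediated cleavage of the three silyl ethers; the pyridine-buffered reagent is neither basic enough to form the ring A quinone methide or attack the enal nor acidic enough to ionise the benzylic carbinols.

## Compound list

1 | 5-bromo-2-hydroxy-3-methoxybenzaldehyde | O=Cc1cc(Br)cc(OC)c1O | starting material
2 | 5-bromo-3-methoxy-2-(methoxymethoxy)benzaldehyde | COCOc1c(OC)cc(Br)cc1C=O | intermediate
3 | 2-[5-bromo-3-methoxy-2-(methoxymethoxy)phenyl]acetonitrile | COCOc1c(OC)cc(Br)cc1CC#N | intermediate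
4 | 2-[5-bromo-3-methoxy-2-(methoxymethoxy)phenyl]acetic acid | COCOc1c(OC)cc(Br)cc1CC(=O)O | intermediate
5 | (R)-4-benzyloxazolidin-2-one | O=C1N[C@H](Cc2ccccc2)CO1 | starting material
6 | 2-[5-bromo-3-methoxy-2-(methoxymethoxy)phenyl]acetic pivalic anhydride (formed in the flask) | COCOc1c(OC)cc(Br)cc1CC(=O)OC(=O)C(C)(C)C | intermediate
7 | (R)-4-benzyl-3-{2-[5-bromo-3-methoxy-2-(methoxymethoxy)phenyl]acetyl}oxazolidin-2-one | COCOc1c(OC)cc(Br)cc1CC(=O)N1[C@H](Cc2ccccc2)COC1=O | intermediate
8 | syringaldehyde (4-hydroxy-3,5-dimethoxybenzaldehyde) | COc1cc(C=O)cc(OC)c1O | starting material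
9 | 3,5-dimethoxy-4-(methoxymethoxy)benzaldehyde | COCOc1c(OC)cc(C=O)cc1OC | intermediate
10 | (R)-4-benzyl-3-{(2R,3R)-2-[5-bromo-3-methoxy-2-(methoxymethoxy)phenyl]-3-[3,5-dimethoxy-4-(methoxymethoxy)phenyl]-3-hydroxypropanoyl}oxazolidin-2-one | COCOc1c(OC)cc(cc1OC)[C@H](O)[C@H](C(=O)N1[C@H](Cc2ccccc2)COC1=O)c1cc(Br)cc(OC)c1OCOC | intermediate
11 | (1R,2S)-2-[5-bromo-3-methoxy-2-(methoxymethoxy)phenyl]-1-[3,5-dimethoxy-4-(methoxymethoxy)phenyl]propane-1,3-diol | COCOc1c(OC)cc(cc1OC)[C@H](O)[C@H](CO)c1cc(Br)cc(OC)c1OCOC | intermediate
12 | (1R,2S)-2-(5-bromo-2-hydroxy-3-methoxyphenyl)-1-(4-hydroxy-3,5-dimethoxyphenyl)propane-1,3-diol (formed in the flask) | COc1cc(cc(OC)c1O)[C@H](O)[C@H](CO)c1cc(Br)cc(OC)c1O | intermediate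
13 | [(2R,3S)-5-bromo-2-(4-hydroxy-3,5-dimethoxyphenyl)-7-methoxy-2,3-dihydrobenzofuran-3-yl]methanol | COc1cc([C@@H]2Oc3c(OC)cc(Br)cc3[C@H]2CO)cc(OC)c1O | intermediate
14 | tert-butyl{[(2R,3S)-5-bromo-2-[4-(tert-butyldimethylsilyloxy)-3,5-dimethoxyphenyl]-7-methoxy-2,3-dihydrobenzofuran-3-yl]methoxy}dimethylsilane (formed in the flask) | COc1cc([C@@H]2Oc3c(OC)cc(Br)cc3[C@H]2CO[Si](C)(C)C(C)(C)C)cc(OC)c1O[Si](C)(C)C(C)(C)C | intermediate
15 | 4-[(2R,3S)-5-bromo-3-(tert-butyldimethylsilyloxymethyl)-7-methoxy-2,3-dihydrobenzofuran-2-yl]-2,6-dimethoxyphenol | COc1cc([C@@H]2Oc3c(OC)cc(Br)cc3[C@H]2CO[Si](C)(C)C(C)(C)C)cc(OC)c1O | intermediate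
16 | 4-formyl-2,6-dimethoxyphenyl acetate | COc1cc(C=O)cc(OC)c1OC(C)=O | intermediate
17 | ethyl diazoacetate | CCOC(=O)C=[N+]=[N-] | starting material
18 | ethyl (2R,3R)-3-(4-acetoxy-3,5-dimethoxyphenyl)-2-{4-[(2R,3S)-5-bromo-3-(tert-butyldimethylsilyloxymethyl)-7-methoxy-2,3-dihydrobenzofuran-2-yl]-2,6-dimethoxyphenoxy}-3-hydroxypropanoate (erythro) | COc1cc([C@@H](O)[C@H](C(=O)OCC)Oc2c(OC)cc([C@@H]3Oc4c(OC)cc(Br)cc4[C@H]3CO[Si](C)(C)C(C)(C)C)cc2OC)cc(OC)c1OC(C)=O | intermediate
19 | (1R,2S)-2-{4-[(2R,3S)-5-bromo-3-(tert-butyldimethylsilyloxymethyl)-7-methoxy-2,3-dihydrobenzofuran-2-yl]-2,6-dimethoxyphenoxy}-1-(4-hydroxy-3,5-dimethoxyphenyl)propane-1,3-diol | COc1cc([C@@H](O)[C@H](CO)Oc2c(OC)cc([C@@H]3Oc4c(OC)cc(Br)cc4[C@H]3CO[Si](C)(C)C(C)(C)C)cc2OC)cc(OC)c1O | intermediate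
20 | 19 silylated (TBS) on the ring B phenol oxygen, O7′ and O9′, (1R,2S) in the propane chain (formed in the flask) | COc1cc([C@@H](O[Si](C)(C)C(C)(C)C)[C@H](CO[Si](C)(C)C(C)(C)C)Oc2c(OC)cc([C@@H]3Oc4c(OC)cc(Br)cc4[C@H]3CO[Si](C)(C)C(C)(C)C)cc2OC)cc(OC)c1O[Si](C)(C)C(C)(C)C | intermediate
21 | 4-[(1R,2S)-1,3-bis(tert-butyldimethylsilyloxy)-2-{4-[(2R,3S)-5-bromo-3-(tert-butyldimethylsilyloxymethyl)-7-methoxy-2,3-dihydrobenzofuran-2-yl]-2,6-dimethoxyphenoxy}propyl]-2,6-dimethoxyphenol | COc1cc([C@@H](O[Si](C)(C)C(C)(C)C)[C@H](CO[Si](C)(C)C(C)(C)C)Oc2c(OC)cc([C@@H]3Oc4c(OC)cc(Br)cc4[C@H]3CO[Si](C)(C)C(C)(C)C)cc2OC)cc(OC)c1O | intermediate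
22 | 4-formyl-2-methoxyphenyl acetate (vanillin acetate) | COc1cc(C=O)ccc1OC(C)=O | starting material
23 | ethyl (2R,3R)-3-(4-acetoxy-3-methoxyphenyl)-2-(4-{(1R,2S)-1,3-bis(tert-butyldimethylsilyloxy)-2-[4-((2R,3S)-5-bromo-3-(tert-butyldimethylsilyloxymethyl)-7-methoxy-2,3-dihydrobenzofuran-2-yl)-2,6-dimethoxyphenoxy]propyl}-2,6-dimethoxyphenoxy)-3-hydroxypropanoate (erythro) | COc1cc([C@@H](O)[C@H](C(=O)OCC)Oc2c(OC)cc([C@@H](O[Si](C)(C)C(C)(C)C)[C@H](CO[Si](C)(C)C(C)(C)C)Oc3c(OC)cc([C@@H]4Oc5c(OC)cc(Br)cc5[C@H]4CO[Si](C)(C)C(C)(C)C)cc3OC)cc2OC)ccc1OC(C)=O | intermediate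
24 | (1R,2S)-2-(4-{(1R,2S)-1,3-bis(tert-butyldimethylsilyloxy)-2-[4-((2R,3S)-5-bromo-3-(tert-butyldimethylsilyloxymethyl)-7-methoxy-2,3-dihydrobenzofuran-2-yl)-2,6-dimethoxyphenoxy]propyl}-2,6-dimethoxyphenoxy)-1-(4-hydroxy-3-methoxyphenyl)propane-1,3-diol | COc1cc([C@@H](O)[C@H](CO)Oc2c(OC)cc([C@@H](O[Si](C)(C)C(C)(C)C)[C@H](CO[Si](C)(C)C(C)(C)C)Oc3c(OC)cc([C@@H]4Oc5c(OC)cc(Br)cc5[C@H]4CO[Si](C)(C)C(C)(C)C)cc3OC)cc2OC)ccc1O | intermediate
25 | (E)-2-(3,3-diethoxyprop-1-en-1-yl)-4,4,5,5-tetramethyl-1,3,2-dioxaborolane | CCOC(OCC)/C=C/B1OC(C)(C)C(C)(C)O1 | starting material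
26 | diethyl acetal of 27: (E)-3,3-diethoxyprop-1-enyl group on C5 in place of the propenal, otherwise as 27 (formed in the flask) | COc1cc([C@@H](O)[C@H](CO)Oc2c(OC)cc([C@@H](O[Si](C)(C)C(C)(C)C)[C@H](CO[Si](C)(C)C(C)(C)C)Oc3c(OC)cc([C@@H]4Oc5c(OC)cc(/C=C/C(OCC)OCC)cc5[C@H]4CO[Si](C)(C)C(C)(C)C)cc3OC)cc2OC)ccc1O | intermediate
27 | (E)-3-[(2R,3S)-2-{4-[(1R,2S)-1,3-bis(tert-butyldimethylsilyloxy)-1-(4-{[(1R,2S)-1,3-dihydroxy-1-(4-hydroxy-3-methoxyphenyl)propan-2-yl]oxy}-3,5-dimethoxyphenyl)propan-2-yl]oxy-3,5-dimethoxyphenyl}-3-(tert-butyldimethylsilyloxymethyl)-7-methoxy-2,3-dihydrobenzofuran-5-yl]prop-2-enal | COc1cc([C@@H](O)[C@H](CO)Oc2c(OC)cc([C@@H](O[Si](C)(C)C(C)(C)C)[C@H](CO[Si](C)(C)C(C)(C)C)Oc3c(OC)cc([C@@H]4Oc5c(OC)cc(/C=C/C=O)cc5[C@H]4CO[Si](C)(C)C(C)(C)C)cc3OC)cc2OC)ccc1O | intermediate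
28 | (E)-3-{(2R,3S)-2-[4-({(1R,2S)-1-[4-({(1R,2S)-1,3-dihydroxy-1-(4-hydroxy-3-methoxyphenyl)propan-2-yl}oxy)-3,5-dimethoxyphenyl]-1,3-dihydroxypropan-2-yl}oxy)-3,5-dimethoxyphenyl]-3-(hydroxymethyl)-7-methoxy-2,3-dihydrobenzofuran-5-yl}prop-2-enal (CNP0192639.1; 7R,8S,7′R,8′S,2R,3S) | COc1cc([C@@H](O)[C@H](CO)Oc2c(OC)cc([C@@H](O)[C@H](CO)Oc3c(OC)cc([C@@H]4Oc5c(OC)cc(/C=C/C=O)cc5[C@H]4CO)cc3OC)cc2OC)ccc1O | target

## Step count and least certain steps

Total: 17 steps. Longest linear sequence: 15 steps (steps 1–4, 6–9 and 11–17, from 1). Steps 5 and 10 are one-step branches from 8.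

Step 11 (key step, proposed new method). The most likely failure is a 1,2-proton shift of the oxonium ylide that outruns the addition to the aldehyde, so that plain O–H insertion dominates. The second is poor facial or erythro/threo discrimination if C–C bond formation takes place on a rhodium-bound ylide outside the chiral acid pocket; as a further uncertainty, the intrinsic diastereofacial preference of the aryloxy enol is unknown and the erythro outcome rests entirely on the acid. Carbene dimerisation and carbonyl ylide formation with the excess aldehyde are minor competing processes. Fallback with known chemistry, from 15 back to the route at 19: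
- 15 is O-alkylated (K2CO3, acetone) with (R)-4-benzyl-3-(2-bromoacetyl)oxazolidin-2-one F1, made from 5, n-BuLi and bromoacetyl bromide. This gives the aryloxyacetyl imide (R)-4-benzyl-3-[2-(aryloxy)acetyl]oxazolidin-2-one F2.
- The dibutylboron enolate of F2 (Bu2BOTf, iPr2NEt, CH2Cl2, −78 °C) adds to 16 in an Evans syn aldol reaction and should give the threo (2R,3S) adduct F3, in which C8′ already has its final arrangement and C7′ is epimeric.
- Mitsunobu reaction with 4-nitrobenzoic acid (PPh3, DIAD, THF) inverts C7′ and gives the (2R,3R) 4-nitrobenzoate F4. SN2 displacement is favoured because the acetoxy-substituted ring B stabilises a benzylic cation poorly.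
- LiBH4 then cleaves the imide, the nitrobenzoate and the aryl acetate in one operation and returns to the route at 19.

Step 14 (proposed new method). The failure processes are the same as in step 11: proton shift before trapping, and insufficient control by the acid. The risk is correlated with step 11, since substrate class and catalyst are the same. Fallback with known chemistry, from 21 back to the route at 24:
- 21 is O-alkylated with F1 (K2CO3, acetone) to the aryloxyacetyl imide F5.
- The boron enolate of F5 adds to 22 in an Evans syn aldol reaction to give the threo adduct F6 (C8 correct, C7 epimeric).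
- Mitsunobu inversion with 4-nitrobenzoic acid gives the 4-nitrobenzoate F7.
- LiBH4 cleaves the imide, the nitrobenzoate and the ring A acetate and returns to the route at 24.

Step 8. The benzylic cation or quinone methide may alkylate the electron-rich rings of a second molecule, liberated formaldehyde may be captured by the arenes, and equilibration to the trans isomer may be incomplete if the acid is too weak. Fallback, from 11 back to the route at 13: deprotection and ring closure are separated and the protic acid is removed from the first event. The MOM groups are cleaved under non-ionising conditions with TMSOTf and 2,2′-bipyridyl in CH2Cl2 followed by water, and the bisphenol 12 is isolated. 12 is then closed in a separate operation with a catalytic amount of TsOH·H2O in dilute CH2Cl2 to give 13. No new compound is involved.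

Step 16. Oxidative addition into the electron-rich C5–Br bond may be slow. The phenolic arylglycerol unit A would then be exposed to warm aqueous base for a long time (epimerisation at C7 through a quinone methide, or fragmentation), and the alkenylboronate may be lost by protodeboronation. Fallback, from 24 back to the route at 26 and 27: a base-free Stille coupling. (E)-Tributyl(3,3-diethoxyprop-1-en-1-yl)stannane F8 is prepared by radical hydrostannylation of 3,3-diethoxyprop-1-yne (Bu3SnH, AIBN) and coupled with 24 using Pd(PPh3)4 in toluene at 80 °C. This gives the acetal 26, which is hydrolysed with PPTS as in the route to 27.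

## Further compounds

F1 | step 11 | (R)-4-benzyl-3-(2-bromoacetyl)oxazolidin-2-one | O=C(CBr)N1[C@H](Cc2ccccc2)COC1=O
F2 | step 11 | (R)-4-benzyl-3-[2-{4-[(2R,3S)-5-bromo-3-(tert-butyldimethylsilyloxymethyl)-7-methoxy-2,3-dihydrobenzofuran-2-yl]-2,6-dimethoxyphenoxy}acetyl]oxazolidin-2-one | COc1cc([C@@H]2Oc3c(OC)cc(Br)cc3[C@H]2CO[Si](C)(C)C(C)(C)C)cc(OC)c1OCC(=O)N1[C@H](Cc2ccccc2)COC1=O
F3 | step 11 | (R)-4-benzyl-3-[(2R,3S)-3-(4-acetoxy-3,5-dimethoxyphenyl)-2-{4-[(2R,3S)-5-bromo-3-(tert-butyldimethylsilyloxymethyl)-7-methoxy-2,3-dihydrobenzofuran-2-yl]-2,6-dimethoxyphenoxy}-3-hydroxypropanoyl]oxazolidin-2-one (threo) | COc1cc([C@H](O)[C@H](C(=O)N5[C@H](Cc6ccccc6)COC5=O)Oc2c(OC)cc([C@@H]3Oc4c(OC)cc(Br)cc4[C@H]3CO[Si](C)(C)C(C)(C)C)cc2OC)cc(OC)c1OC(C)=O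
F4 | step 11 | (2R,3R) 4-nitrobenzoate of the C7′-inverted adduct: as F3 with the carbinol inverted and esterified with 4-nitrobenzoic acid (erythro) | COc1cc([C@@H](OC(=O)c7ccc(cc7)[N+](=O)[O-])[C@H](C(=O)N5[C@H](Cc6ccccc6)COC5=O)Oc2c(OC)cc([C@@H]3Oc4c(OC)cc(Br)cc4[C@H]3CO[Si](C)(C)C(C)(C)C)cc2OC)cc(OC)c1OC(C)=O
F5 | step 14 | (R)-4-benzyl-3-[2-(aryloxy)acetyl]oxazolidin-2-one in which aryl is the ring B of 21 (O-alkylation product of 21 with F1) | COc1cc([C@@H](O[Si](C)(C)C(C)(C)C)[C@H](CO[Si](C)(C)C(C)(C)C)Oc2c(OC)cc([C@@H]3Oc4c(OC)cc(Br)cc4[C@H]3CO[Si](C)(C)C(C)(C)C)cc2OC)cc(OC)c1OCC(=O)N1[C@H](Cc2ccccc2)COC1=O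
F6 | step 14 | (R)-4-benzyl-3-[(2R,3S)-3-(4-acetoxy-3-methoxyphenyl)-3-hydroxy-2-(ring B aryloxy of 21)propanoyl]oxazolidin-2-one (threo) | COc1cc([C@H](O)[C@H](C(=O)N7[C@H](Cc8ccccc8)COC7=O)Oc2c(OC)cc([C@@H](O[Si](C)(C)C(C)(C)C)[C@H](CO[Si](C)(C)C(C)(C)C)Oc3c(OC)cc([C@@H]4Oc5c(OC)cc(Br)cc5[C@H]4CO[Si](C)(C)C(C)(C)C)cc3OC)cc2OC)ccc1OC(C)=O
F7 | step 14 | (2R,3R) 4-nitrobenzoate of the C7-inverted adduct: as F6 with the carbinol inverted and esterified with 4-nitrobenzoic acid (erythro) | COc1cc([C@@H](OC(=O)c9ccc(cc9)[N+](=O)[O-])[C@H](C(=O)N7[C@H](Cc8ccccc8)COC7=O)Oc2c(OC)cc([C@@H](O[Si](C)(C)C(C)(C)C)[C@H](CO[Si](C)(C)C(C)(C)C)Oc3c(OC)cc([C@@H]4Oc5c(OC)cc(Br)cc5[C@H]4CO[Si](C)(C)C(C)(C)C)cc3OC)cc2OC)ccc1OC(C)=O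
F0 | step 8 | none | none
F8 | step 16 | (E)-tributyl(3,3-diethoxyprop-1-en-1-yl)stannane | CCCC[Sn](CCCC)(CCCC)/C=C/C(OCC)OCC
A1 | alternative 1 | [(2R,3S)-5-bromo-2-(4-hydroxy-3,5-dimethoxyphenyl)-7-methoxy-2,3-dihydrobenzofuran-3-yl]methanol (identical with 13) | COc1cc([C@@H]2Oc3c(OC)cc(Br)cc3[C@H]2CO)cc(OC)c1O
A2 | alternative 1 | (1S,2S)-2-(5-bromo-2-hydroxy-3-methoxyphenyl)-1-(4-hydroxy-3,5-dimethoxyphenyl)propane-1,3-diol (C1 epimer of 12) | COc1cc(cc(OC)c1O)[C@@H](O)[C@H](CO)c1cc(Br)cc(OC)c1O
A3 | alternative 2 | tert-butyl{[(2R,3S)-5-chloro-2-(3,5-dimethoxy-4-triisopropylsilyloxyphenyl)-7-methoxy-2,3-dihydrobenzofuran-3-yl]methoxy}dimethylsilane | COc1cc([C@@H]2Oc3c(OC)cc(Cl)cc3[C@H]2CO[Si](C)(C)C(C)(C)C)cc(OC)c1O[Si](C(C)C)(C(C)C)C(C)C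
A4 | alternative 2 | 3-{[(1R,2S)-2-(tert-butyldimethylsilyloxymethyl)-1-(3,5-dimethoxy-4-triisopropylsilyloxyphenyl)but-3-yn-1-yl]oxy}-6-chloro-4-methoxypyridazine | COc1cc([C@H](Oc2nnc(Cl)cc2OC)[C@H](CO[Si](C)(C)C(C)(C)C)C#C)cc(OC)c1O[Si](C(C)C)(C(C)C)C(C)C
A5 | alternative 3 | methyl (2R,3R)-5-bromo-2-(4-tert-butyldimethylsilyloxy-3,5-dimethoxyphenyl)-7-methoxy-2,3-dihydrobenzofuran-3-carboxylate (trans) | COc1cc([C@@H]2Oc3c(OC)cc(Br)cc3[C@H]2C(=O)OC)cc(OC)c1O[Si](C)(C)C(C)(C)C
A6 | alternative 3 | methyl 2-{5-bromo-2-[(4-tert-butyldimethylsilyloxy-3,5-dimethoxyphenyl)methoxy]-3-methoxyphenyl}-2-diazoacetate | COC(=O)C(=[N+]=[N-])c1cc(Br)cc(OC)c1OCc1cc(OC)c(O[Si](C)(C)C(C)(C)C)c(OC)c1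
A7 | alternative 3 | methyl (2R,3S)-5-bromo-2-(4-tert-butyldimethylsilyloxy-3,5-dimethoxyphenyl)-7-methoxy-2,3-dihydrobenzofuran-3-carboxylate (cis) | COc1cc([C@@H]2Oc3c(OC)cc(Br)cc3[C@@H]2C(=O)OC)cc(OC)c1O[Si](C)(C)C(C)(C)C
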